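## Structural features

The target joins a eudesmane decalin through one methylene carbon (C16) to a hexasubstituted phloroglucinol that carries three free hydroxyls, one formyl and one 3-methylbutanoyl group. In eudesmane numbering ring B is the saturated ring C1–C2–C3–C4–C5–C10 and ring A the cyclohexene C5(=C6)–C7–C8–C9–C10; C10 is quaternary (methyl C14), C1 bears C16, C4 bears methyl C15 and C7 bears the isopropenyl group C11–C13. With the face of the C10 methyl called β, the C1 arylmethyl and the C4 methyl are also β and the C7 isopropenyl is α; C1 and C10 are directly bonded, C4 and C10 flank the sp2 carbon C5, and C7 is allylic on the far side of C5=C6. Fragile elements are the trisubstituted C5=C6 and the 1,1-disubstituted C11=C12 alkenes (both protonate to tertiary cations), the allylic stereocentres C4 and C7, and the electron-rich formyl-acyl-triphenol, which is sensitive to air and to condensation. The real difficulty lies in the contiguous C1/C10 pair (a quaternary methyl carbon next to a tertiary carbon with a bulky benzylic arm on the same face), in the remote C4 methyl, and in decorating and unmasking the arene without strong acid. The key step exploits that ring B holds C10 and C1 side by side while its C4–C5 edge is shared with the alkene carbon of a ring A that is a carvone ring: ring B can be laid onto ring A by a [4+2] union of the diene C10=C5–C4=C3 with a C1–C2 unit whose acyl carbon is C16 and already carries the arene. An oxygen at C6, absent from the target, serves as a control element twice, first to shield one face of the diene and later to deliver hydrogen to C4.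

## Logic of the disconnections

25 to 24: the three phenolic O–H groups are traced back to O–CH3, so three O–C bonds are broken last in the forward direction. Methyl ethers are the one phenol protection that survives organoaluminium, hydride, organolithium and oxidant alike. The gain is an air-stable, non-acidic arene in 24. The demand is a dealkylation that spares two acid-sensitive alkenes; because every methoxy group of 24 lies ortho to a carbonyl, nucleophilic (thiolate) cleavage under basic conditions is chosen.

24 to 23 to 18 and 19: the aryl–C(=O) bond of the 3-methylbutanoyl group and the aryl–CHO bond are cut. In 18 both ring positions are C–H flanked by two methoxy groups, so both can be metalated; this keeps Lewis acids of the Friedel–Crafts kind away from the alkenes. The gain is an undecorated, symmetric trimethoxyphenyl ring in 18 and a purchasable aldehyde 19. The demand is a second metalation in the presence of a lithium alkoxide, and a later oxidation of the carbinol 23.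

18 to 16: the C16 methylene is traced back to a C16 carbonyl. This carbonyl is what makes the two-carbon partner a dienophile and what makes C1 epimerisable. The demand is deoxygenation of a doubly flanked aryl ketone without touching the alkenes, met by hydride reduction followed by silane capture of the very stabilised benzylic cation at low temperature.

16 to 13 to 12: the C4–H bond and the C5=C6 position are traced back to a C4=C5 alkene with a 6β oxygen. A cycloaddition leaves exactly this tetrasubstituted alkene, and an allylic diazene at C6 moves it while placing hydrogen on a defined face of C4. The gain is that C4 need not be set during ring construction. The demand is an invertive displacement at the hindered C6 carbinol and the β configuration of the C6 oxygen.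

12 to 8 and 10: C1–C10 and C2–C3 are cut and ring B is opened. This removes one ring, two skeletal bonds and the C1/C10 stereo pair in one move and divides the molecule into a chiral-pool diene and an achiral enone that carries the arene. The forward step must be regioselective (acyl carbon on C1), face-selective (C10 methyl trans to the C7 isopropenyl) and must end with C1 cis to the C10 methyl.

8 to 6 and 7: the C4–C5 bond of the diene arm is cut. A cross-coupling of an enol triflate with an alkenylboronate fixes the diene position without any isomerisable intermediate. The demand is coupling at a tetrasubstituted, flanked triflate.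

6 to 4 to 3 to 1: the C5–O triflate bond, the C9–H bond and the C6–O bond are removed in turn. Conjugate hydride addition to the enone gives the one enolate regioisomer needed for triflation, and kinetic enolate hydroxylation places oxygen at C6 trans to the isopropenyl group. All carbon atoms and the C7 configuration of ring A come from 1.

10 to 9: the terminal C=CH2 bond is cut to a methyl ketone and formaldehyde, so the dienophile is one step from a purchasable ketone.

## Other disconnections considered

Alternative 1: Both rings are cut at once (C1–C2, C3–C4, C9–C10, C7–C8), leading to the acyclic cross-conjugated triene A2. In the forward key step acrolein A3, activated as an iminium ion by a chiral imidazolidinone salt, would add to the C1=C10–C5=C4 diene of A2; the ring B alkene so formed completes a second diene, which would add phenyl vinyl sulfone A4 in the same pot to give A1. In its favour: two rings, four skeletal bonds and all four ring stereocentres arise in one operation. C1 and C4 would be set directly in the first cycloaddition, with no equilibration and no alkene transposition, and the arene is already attached through CH2, so no ketone has to be deoxygenated. On convergence and on direct control of C1 and C4 it is the better plan. Against it here: A2 offers two dienes that share the C4=C5 alkene, so site selectivity must be won. Both termini of the first diene are substituted, which is a slow case for iminium catalysis. The second cycloaddition must build the quaternary C10 with a weak dienophile and no Lewis acid. Three helper groups then have to go (formyl by decarbonylation with RhCl(PPh3)3, sulfonyl reductively, pivalate to isopropenyl by elimination), and the arene end game is unchanged. The chosen plan has one diene, one cycloaddition and the absolute configuration from 1 instead of from a catalyst. In step count the alternative is expected to be longer once A2 and the three removals are included.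

Alternative 2: The C1–C16 bond is made as one edge of a cyclopropane whose other edge, C2–C16, is temporary. In the forward key step Et2Zn and CH2I2, directed by the 3β-hydroxyl of dienol A6, would cyclopropanate C1=C2 to give A5. Oxidation to the cyclopropyl enone A7 and opening at C16 by an aryl nucleophile would then cleave C2–C16. In its favour: hydroxyl-directed cyclopropanation is reliable and stereospecific and would place C16 on the β face of C1 without equilibration. The quaternary C10 trans to the isopropenyl group is the normal outcome of annulation chemistry starting from 1. No benzylic ketone needs removal. On control of C10 and C1 it is the equal of, or better than, the chosen plan. Against it here: A6 is a bis-allylic alcohol prone to ionisation and aromatising rearrangement. Opening a singly activated cyclopropyl ketone with a hindered, trioxygenated aryl nucleophile is the least secure link. The leftover oxygen sits at C3, on the wrong side of C4: an allylic transposition from C3 would deliver hydrogen to C5, not C4, so the C5=C6 alkene and the C4 centre need further steps. The route is linear and expected to be longer than the chosen one.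

Alternative 3: The benzene ring itself is cut, between the carbon bearing the 3-methylbutanoyl group and its neighbouring C–OH carbon. In the forward key step Mg(OMe)2 in methanol would open pyrone A9 to the triketo ester A10, whose C6 carbanion would attack the ester carbonyl (Claisen-type closure) to give A8; formylation of the one free ring position would then give 25. In its favour: no phenol protection at all, so the weakest step of the chosen plan (triple demethylation) disappears. The acyl group is placed by construction, and the arene is formed under mild base, which the alkenes tolerate. On protecting-group economy and mildness it is the better plan, and the arene part is about equal in step count. Against it here: closure by C-acylation competes with aldol-type closure to a resorcylate and with return to a pyrone, and the bulky substituent next to the ester in A10 should slow the desired mode. A9 also needs a terpene half that already contains both rings and all four stereocentres, so the skeleton problem stays as it is. The chosen plan carries a preformed arene whose substitution pattern is never in question, at the price of methyl ethers.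

Key step: step 6

Assumption: 9 is taken as a purchasable ketone, and the carbinol carbon created in steps 9 and 10 is drawn without configuration because both epimers converge.

## Route

Step 1
Reactants: 1 (S)-(+)-carvone
Product: 3 (5R,6R)-6-hydroxycarvone (hydroxyl trans to isopropenyl), via potassium dienolate of carvone 2 (not isolated)
Conditions: KN(SiMe3)2, THF, −78 °C; 2-(phenylsulfonyl)-3-phenyloxaziridine, −78 °C; aq. NH4Cl
Reagents that add atoms: 2-(phenylsulfonyl)-3-phenyloxaziridine, O=S(=O)(N1OC1c1ccccc1)c1ccccc1
Why: Kinetic deprotonation at the α′ methylene (future C6) gives the cross-conjugated dienolate 2, and oxygen transfer from the N-sulfonyloxaziridine (enolate hydroxylation) should occur anti to the adjacent isopropenyl group, setting C6 trans to C7. The potassium counter-ion limits addition of the enolate to the sulfonimine by-product.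

Step 2
Reactants: 3 (5R,6R)-6-hydroxycarvone
Product: 4 (5R,6R)-6-(tert-butyldimethylsilyloxy)carvone
Conditions: TBSCl, imidazole, DMAP (cat.), DMF, rt
Reagents that add atoms: tert-butyldimethylsilyl chloride, C[Si](C)(Cl)C(C)(C)C
Why: Standard O-silylation of a secondary α-hydroxy ketone under mild base, which should not epimerise C6; the silyl ether protects the ketol and later acts as the steric shield of the diene.

Step 3
Reactants: 4 (5R,6R)-6-(tert-butyldimethylsilyloxy)carvone
Product: 6 6-(tert-butyldimethylsilyloxy)-2-methyl-5-(prop-1-en-2-yl)cyclohex-1-en-1-yl trifluoromethanesulfonate (silyloxy trans to isopropenyl; both centres as in 4), via lithium enolate 5 (not isolated)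
Conditions: LiBH(s-Bu)3, THF, −78 °C; PhNTf2, −78 → 0 °C
Reagents that add atoms: N-phenylbis(trifluoromethanesulfonimide), O=S(=O)(N(c1ccccc1)S(=O)(=O)C(F)(F)F)C(F)(F)F
Why: The bulky borohydride adds hydride to the unsubstituted β-carbon (future C9) of the enone (1,4-reduction) and gives the tetrasubstituted enolate 5 as a single regioisomer, which is O-sulfonylated by the triflimide. No stereocentre is formed and C6 and C7 are untouched.

Step 4
Reactants: 6 enol triflate; 7 isopropenylboronic acid pinacol ester
Product: 8 tert-butyldimethylsilyl ether of trans-3-methyl-2,6-di(prop-1-en-2-yl)cyclohex-2-en-1-ol (diene C10=C5–C4=C3 with 6β-silyloxy and 7α-isopropenyl in eudesmane terms)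
Conditions: Pd(dppf)Cl2 (cat.), K3PO4, 1,4-dioxane–H2O, 70 °C
Reagents that add atoms: none
Why: Suzuki–Miyaura coupling of an enol triflate with an alkenylboronate (oxidative addition, transmetalation, reductive elimination) forms C4–C5 and completes the diene without touching the stereocentres. The bidentate phosphine is chosen for the flanked, tetrasubstituted triflate.

Step 5
Reactants: 9 2′,4′,6′-trimethoxyacetophenone
Product: 10 1-(2,4,6-trimethoxyphenyl)prop-2-en-1-one
Conditions: (CH2O)n, i-Pr2NH·CF3CO2H, CF3CO2H (cat.), THF, reflux; used fresh
Reagents that add atoms: paraformaldehyde (as formaldehyde), C=O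
Why: Mannich-type α-methylenation: the enol of the methyl ketone adds to the iminium ion formed from formaldehyde and the secondary ammonium salt, and the amine is then lost by β-elimination. The ketone has only one enolisable site.

Step 6
Reactants: 8 carvone-derived diene; 10 1-(2,4,6-trimethoxyphenyl)prop-2-en-1-one
Product: 12 1β-(2,4,6-trimethoxybenzoyl)-6β-(tert-butyldimethylsilyloxy)eudesma-4,11-diene (C10 methyl β; C7 isopropenyl α), via endo adduct (1α-aroyl epimer) 11 (not isolated)
Conditions: Me2AlCl, CH2Cl2, −78 → −20 °C; aq. potassium sodium tartrate; crude: NaOMe (cat.), MeOH–THF, 40 °C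
Reagents that add atoms: none
Why: This is a Lewis-acid-promoted normal-demand Diels–Alder reaction: Me2AlCl binds the ketone of 10 (with an ortho methoxy oxygen), lowers its LUMO and also scavenges protic acid that would ionise the allylic silyl ether of 8. The closest known reaction type is the Lewis-acid cycloaddition of 1-methyl-2-vinylcyclohexene dienes with enones, which builds a quaternary methyl-bearing carbon despite the cis methyl at the diene terminus. Ring B closes in one concerted, asynchronous, suprafacial [4+2] event in which C2–C3 forms ahead of C1–C10, so no separate ring-closure mode has to be chosen. The unsubstituted and most nucleophilic terminus C3 pairs with the enone β-carbon, which places the acyl carbon on C1 next to C10. C10 is set by facial selectivity: allylic strain with the C4 methyl of the diene arm forces the C6 silyloxy group pseudoaxial on the β face, so the dienophile should add from the α face and the C10 methyl is pushed β, trans to the C7 isopropenyl. C1 is set in two stages: the endo transition state should give 11 with the aroyl group trans to the C10 methyl, and enolisation with NaOMe then moves it to the equatorial position cis to that methyl, C1 being the only acidic stereocentre. The equilibration is placed here because in this Δ4 series the C10 methyl is pseudoaxial on ring B and the 1β-aroyl group equatorial, a preference that is not assured once the alkene has moved. The step thus needs regio-, facial and C1 selectivity, secured respectively by diene polarisation, by the silyloxy group and by thermodynamics.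

Step 7
Reactants: 12 1β-aroyl-6β-silyloxy-eudesma-4,11-diene
Product: 13 1β-(2,4,6-trimethoxybenzoyl)eudesma-4,11-dien-6β-ol
Conditions: Bu4NF, THF, 0 °C → rt
Reagents that add atoms: none
Why: Fluoride cleaves the Si–O bond, driven by the strong Si–F bond. The mildly basic medium leaves C1 at its equilibrium configuration and does not touch the alkenes.

Step 8
Reactants: 13 1β-aroyl-eudesma-4,11-dien-6β-ol
Product: 16 1β-(2,4,6-trimethoxybenzoyl)-4αH-eudesma-5,11-diene (C4 methyl β), via N-allyl sulfonylhydrazone 14 (not isolated), via allylic diazene 15 (not isolated)
Conditions: PPh3, DEAD, IPNBSH (N-isopropylidene-N′-2-nitrobenzenesulfonylhydrazine), THF, 0 °C → rt; then CF3CH2OH–H2O, rt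
Reagents that add atoms: none
Why: Mitsunobu displacement at C6 with inversion gives 14 (nitrogen on the α face); hydrolysis of the hydrazone and loss of the sulfinate give the monoalkyl diazene 15. This loses N2 by a retro-ene shift that passes its hydrogen suprafacially to C4 on the α face while the alkene moves to C5=C6 (reductive allylic transposition), so the C4 methyl ends β, cis to the C10 methyl. The acetone-protected hydrazide is used because it tolerates the higher temperature that a hindered carbinol needs.

Step 9
Reactants: 16 1β-(2,4,6-trimethoxybenzoyl)-eudesma-5,11-diene
Product: 18 1β-(2,4,6-trimethoxybenzyl)-4αH-eudesma-5,11-diene, via benzylic carbinol 17 (not isolated)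
Conditions: LiAlH4, THF, 0 °C → rt; aq. potassium sodium tartrate; crude: Et3SiH, BF3·OEt2, CH2Cl2, −78 °C
Reagents that add atoms: none
Why: Hydride reduction gives the carbinol 17, which ionises at −78 °C to a benzylic cation stabilised by three methoxy groups and is captured by the silane (ionic deoxygenation). At this temperature the isolated alkenes should not be protonated, and C1 is not involved. The acid-labile carbinol is carried on crude.

Step 10
Reactants: 18 1β-(2,4,6-trimethoxybenzyl)-eudesma-5,11-diene; 19 3-methylbutanal
Product: 23 3-[(eudesma-5,11-dien-1β-yl)methyl]-5-(1-hydroxy-3-methylbutyl)-2,4,6-trimethoxybenzaldehyde (carbinol epimers), via aryllithium 20 (not isolated), via lithium alkoxide 21 (not isolated), via lithiated alkoxide 22 (not isolated)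
Conditions: n-BuLi, TMEDA, THF, 0 °C; 19, −78 °C; n-BuLi, 0 °C; DMF, −78 → 0 °C; aq. NH4Cl
Reagents that add atoms: N,N-dimethylformamide, CN(C)C=O
Why: Directed ortho-metalation occurs at the only two ring C–H positions, each flanked by two methoxy groups. The first aryllithium adds to the aldehyde, the lithium alkoxide so formed tolerates a second metalation at the remaining position, and DMF delivers the formyl group. No Lewis acid meets the alkenes, and the new carbinol centre is removed in step 11.

Step 11
Reactants: 23 hydroxy aldehyde
Product: 24 3-[(eudesma-5,11-dien-1β-yl)methyl]-2,4,6-trimethoxy-5-(3-methylbutanoyl)benzaldehyde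
Conditions: Dess–Martin periodinane, NaHCO3, CH2Cl2, 0 °C → rt
Reagents that add atoms: none
Why: Hypervalent-iodine oxidation of the secondary benzylic carbinol to the ketone; the buffered, non-acidic medium leaves the aldehyde, the arene and both alkenes alone.

Step 12
Reactants: 24 tri-O-methyl ether of the target
Product: 25 target: 3-[(4αH-eudesma-5,11-dien-1β-yl)methyl]-2,4,6-trihydroxy-5-(3-methylbutanoyl)benzaldehyde (C10 methyl β, C4 methyl β, C7 isopropenyl α)
Conditions: NaSEt (excess), DMF, 110 °C; cold 1 M HCl
Reagents that add atoms: none
Why: The thiolate removes each methyl group by SN2 attack at carbon; every methoxy group lies ortho to a carbonyl, so each phenoxide leaves as a vinylogous carboxylate. The basic medium cannot protonate the alkenes, and the aldehyde has no α-hydrogen and returns from any hemithioacetal on acidification.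

## Compound list

1 | (S)-(+)-carvone | C=C(C)[C@@H]1CC(=O)C(C)=CC1 | starting material
2 | potassium dienolate of carvone | C=C(C)[C@@H]1C=C(O[K])C(C)=CC1 | intermediate
3 | (5R,6R)-6-hydroxycarvone | C=C(C)[C@@H]1[C@@H](O)C(=O)C(C)=CC1 | intermediate
4 | (5R,6R)-6-(tert-butyldimethylsilyloxy)carvone | C=C(C)[C@@H]1[C@@H](O[Si](C)(C)C(C)(C)C)C(=O)C(C)=CC1 | intermediate
5 | lithium enolate from conjugate reduction of 4 | C=C(C)[C@@H]1[C@@H](O[Si](C)(C)C(C)(C)C)C(O[Li])=C(C)CC1 | intermediate
6 | 6-(tert-butyldimethylsilyloxy)-2-methyl-5-(prop-1-en-2-yl)cyclohex-1-en-1-yl triflate | C=C(C)[C@@H]1[C@@H](O[Si](C)(C)C(C)(C)C)C(OS(=O)(=O)C(F)(F)F)=C(C)CC1 | intermediate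
7 | isopropenylboronic acid pinacol ester | C=C(C)B1OC(C)(C)C(C)(C)O1 | starting material
8 | silyl ether of trans-3-methyl-2,6-di(prop-1-en-2-yl)cyclohex-2-en-1-ol (diene) | C=C(C)[C@@H]1[C@@H](O[Si](C)(C)C(C)(C)C)C(C(C)=C)=C(C)CC1 | intermediate
9 | 2′,4′,6′-trimethoxyacetophenone | CC(=O)c1c(OC)cc(OC)cc1OC | starting material
10 | 1-(2,4,6-trimethoxyphenyl)prop-2-en-1-one | C=CC(=O)c1c(OC)cc(OC)cc1OC | intermediate
11 | endo adduct, 1α-aroyl epimer of 12 | C=C(C)[C@@H]1[C@@H](O[Si](C)(C)C(C)(C)C)C2=C(C)CC[C@H](C(=O)c3c(OC)cc(OC)cc3OC)[C@]2(C)CC1 | intermediate
12 | 1β-(2,4,6-trimethoxybenzoyl)-6β-(tert-butyldimethylsilyloxy)eudesma-4,11-diene | C=C(C)[C@@H]1[C@@H](O[Si](C)(C)C(C)(C)C)C2=C(C)CC[C@@H](C(=O)c3c(OC)cc(OC)cc3OC)[C@]2(C)CC1 | intermediate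
13 | 1β-(2,4,6-trimethoxybenzoyl)eudesma-4,11-dien-6β-ol | C=C(C)[C@@H]1[C@@H](O)C2=C(C)CC[C@@H](C(=O)c3c(OC)cc(OC)cc3OC)[C@]2(C)CC1 | intermediate
14 | 6α-N-(2-nitrobenzenesulfonyl)-N′-isopropylidenehydrazino adduct | C=C(C)[C@@H]1[C@H](N(N=C(C)C)S(=O)(=O)c3ccccc3[N+](=O)[O-])C2=C(C)CC[C@@H](C(=O)c4c(OC)cc(OC)cc4OC)[C@]2(C)CC1 | intermediate
15 | 6α-allylic diazene | C=C(C)[C@@H]1[C@H](N=N)C2=C(C)CC[C@@H](C(=O)c3c(OC)cc(OC)cc3OC)[C@]2(C)CC1 | intermediate
16 | 1β-(2,4,6-trimethoxybenzoyl)-4αH-eudesma-5,11-diene | C=C(C)[C@@H]1C=C2[C@@H](C)CC[C@@H](C(=O)c3c(OC)cc(OC)cc3OC)[C@]2(C)CC1 | intermediate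
17 | benzylic carbinol from 16 (C16 epimers) | C=C(C)[C@@H]1C=C2[C@@H](C)CC[C@@H](C(O)c3c(OC)cc(OC)cc3OC)[C@]2(C)CC1 | intermediate
18 | 1β-(2,4,6-trimethoxybenzyl)-4αH-eudesma-5,11-diene | C=C(C)[C@@H]1C=C2[C@@H](C)CC[C@@H](Cc3c(OC)cc(OC)cc3OC)[C@]2(C)CC1 | intermediate
19 | 3-methylbutanal | CC(C)CC=O | starting material
20 | 3-lithio derivative of 18 | C=C(C)[C@@H]1C=C2[C@@H](C)CC[C@@H](Cc3c(OC)c([Li])c(OC)cc3OC)[C@]2(C)CC1 | intermediate
21 | lithium alkoxide of the 3-methylbutanal adduct | C=C(C)[C@@H]1C=C2[C@@H](C)CC[C@@H](Cc3c(OC)cc(OC)c(C(O[Li])CC(C)C)c3OC)[C@]2(C)CC1 | intermediate
22 | ring-lithiated lithium alkoxide | C=C(C)[C@@H]1C=C2[C@@H](C)CC[C@@H](Cc3c(OC)c([Li])c(OC)c(C(O[Li])CC(C)C)c3OC)[C@]2(C)CC1 | intermediate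
23 | hydroxy aldehyde (carbinol epimers) | C=C(C)[C@@H]1C=C2[C@@H](C)CC[C@@H](Cc3c(OC)c(C=O)c(OC)c(C(O)CC(C)C)c3OC)[C@]2(C)CC1 | intermediate
24 | tri-O-methyl ether of the target | C=C(C)[C@@H]1C=C2[C@@H](C)CC[C@@H](Cc3c(OC)c(C=O)c(OC)c(C(=O)CC(C)C)c3OC)[C@]2(C)CC1 | intermediate
25 | CNP0564915.1 | C=C(C)[C@@H]1C=C2[C@@H](C)CC[C@@H](Cc3c(O)c(C=O)c(O)c(C(=O)CC(C)C)c3O)[C@]2(C)CC1 | target

## Step count and least certain steps

Total: 12 steps. Longest linear sequence: 11 steps (steps 1–4 and 6–12, from 1).

Step 6 (key step). Most likely to go wrong: weak facial discrimination, because the α face that must be attacked carries the axial C7 isopropenyl group. Alongside this, the cycloaddition of the hindered diene with a bulky, twisted aryl ketone may be slow enough for Lewis-acid ionisation of the allylic silyl ether and oligomerisation of the diene to take over. Incomplete equilibration at the flanked C1 position is a further risk. Fallback, setting out from 8 and returning at 12: replace the enone by acrolein, a small dienophile that should add at −78 °C under Me2AlCl with the same regiochemistry. Its adduct, the 1β-carbaldehyde F1, epimerises at C1 much more readily. 2,4,6-Trimethoxyphenyllithium F2 (from 1,3,5-trimethoxybenzene and n-BuLi) would then add to the aldehyde to give the carbinol F3, and Dess–Martin oxidation of F3 gives 12. The arene thus enters by carbonyl addition instead of with the dienophile.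

Step 8. Most likely to go wrong: slow backside displacement at the pseudoaxial, doubly flanked C6 carbinol, so that elimination to a triene or entry of the nucleophile at C4 (SN2′) competes. Fallback, setting out from 13 and returning at 16: formylate the alcohol (acetic formic anhydride, pyridine) to the allylic formate F4 and subject it to hydrogenolysis with Pd(OAc)2 and n-Bu3P in hot dioxane. Zerovalent palladium ionises the formate from the α face, anti to the leaving group, without a direct substitution at C6. After loss of CO2 the palladium hydride delivers hydrogen from that same face to the more substituted terminus C4, which gives the same 4αH, Δ5 product.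

Step 9. Most likely to go wrong: slow hydride addition to the doubly flanked carbonyl in the first stage. In the second stage a long-lived benzylic cation may lose a proton to a styrene, or acid may be transferred to the alkenes. Fallback, setting out from 17 and returning at 18: trap the cation with thiophenol (catalytic camphorsulfonic acid, CH2Cl2, −40 °C), a far faster nucleophile than a silane, to give the benzylic phenyl sulfide F5. The C–S bond is then cleaved by a radical chain with n-Bu3SnH and AIBN in toluene at 90 °C; the benzylic radical has no favourable cyclisation onto either alkene.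

Step 10. Most likely to go wrong: incomplete second metalation of the lithium alkoxide, or proton transfer from the enolisable aldehyde instead of addition, leaving mixtures of mono-functionalised arenes. Fallback, setting out from 18 and returning at 24: electrophilic decoration. Friedel–Crafts acylation with 3-methylbutanoyl chloride and SnCl4 in CH2Cl2 at −78 °C gives the mono-ketone F6. Formylation of the remaining position with Cl2CHOCH3 and TiCl4 at −78 → −20 °C (Rieche formylation) gives 24 directly, which also omits step 11. The price is exposure of the alkenes to Lewis acid, hence its place as reserve.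

Step 12. Most likely to go wrong: stalling after one or two methyl groups as the ring becomes a polyanion, and attrition of the aldehyde at the temperature the last cleavage needs. Fallback, setting out from 24 and returning at 25: change from nucleophilic attack at methyl under base to chelation-directed activation of the ether oxygen. BCl3 with 2,6-di-tert-butylpyridine in CH2Cl2 at −78 → −20 °C, quenched cold with NaHCO3 in methanol, should cleave each ether through a boron chelate with its neighbouring carbonyl. The hindered base is there to keep protic acid away from the alkenes.

## Further compounds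

F1 | step 6 | 6β-(tert-butyldimethylsilyloxy)eudesma-4,11-diene-1β-carbaldehyde | C=C(C)[C@@H]1[C@@H](O[Si](C)(C)C(C)(C)C)C2=C(C)CC[C@@H](C=O)[C@]2(C)CC1
F2 | step 6 | 2,4,6-trimethoxyphenyllithium | [Li]c1c(OC)cc(OC)cc1OC
F3 | step 6 | carbinol from F1 and F2 (C16 epimers) | C=C(C)[C@@H]1[C@@H](O[Si](C)(C)C(C)(C)C)C2=C(C)CC[C@@H](C(O)c3c(OC)cc(OC)cc3OC)[C@]2(C)CC1
F4 | step 8 | 6β-formate of 13 | C=C(C)[C@@H]1[C@@H](OC=O)C2=C(C)CC[C@@H](C(=O)c3c(OC)cc(OC)cc3OC)[C@]2(C)CC1
F5 | step 9 | benzylic phenyl sulfide from 17 (C16 epimers) | C=C(C)[C@@H]1C=C2[C@@H](C)CC[C@@H](C(Sc3ccccc3)c4c(OC)cc(OC)cc4OC)[C@]2(C)CC1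
F6 | step 10 | mono-(3-methylbutanoyl) derivative of 18 | C=C(C)[C@@H]1C=C2[C@@H](C)CC[C@@H](Cc3c(OC)cc(OC)c(C(=O)CC(C)C)c3OC)[C@]2(C)CC1
F0 | step 12 | none | none
A1 | alternative 1 | eudesm-5-ene with formyl at C2, phenylsulfonyl at C8 and a pivaloyloxymethyl side chain | CC(COC(=O)C(C)(C)C)[C@@H]1C=C2[C@@H](C)CC(C=O)[C@@H](Cc3c(OC)cc(OC)cc3OC)[C@]2(C)CC1S(=O)(=O)c1ccccc1
A2 | alternative 1 | all-E acyclic cross-conjugated triene | CC(COC(=O)C(C)(C)C)/C=C/C(=C\C)/C(C)=C/Cc1c(OC)cc(OC)cc1OC
A3 | alternative 1 | acrolein | C=CC=O
A4 | alternative 1 | phenyl vinyl sulfone | C=CS(=O)(=O)c1ccccc1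
A5 | alternative 2 | 1,2-methano-eudesma-4,11-dien-3-ol | C=C(C)[C@@H]1CC2=C(C)[C@@H](O)[C@H]3C[C@H]3[C@]2(C)CC1
A6 | alternative 2 | eudesma-1,4,11-trien-3β-ol | C=C(C)[C@@H]1CC2=C(C)[C@@H](O)C=C[C@]2(C)CC1
A7 | alternative 2 | 1,2-methano-eudesma-4,11-dien-3-one | C=C(C)[C@@H]1CC2=C(C)C(=O)[C@H]3C[C@H]3[C@]2(C)CC1
A8 | alternative 3 | deformyl target (3-alkyl phlorisovalerophenone) | C=C(C)[C@@H]1C=C2[C@@H](C)CC[C@@H](Cc3c(O)cc(O)c(C(=O)CC(C)C)c3O)[C@]2(C)CC1
A9 | alternative 3 | 3-(eudesmadienylmethyl)-4-hydroxy-6-(4-methyl-2-oxopentyl)-2-pyrone | C=C(C)[C@@H]1C=C2[C@@H](C)CC[C@@H](Cc3c(O)cc(CC(=O)CC(C)C)oc3=O)[C@]2(C)CC1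
A10 | alternative 3 | methyl 2-(eudesmadienylmethyl)-9-methyl-3,5,7-trioxodecanoate | C=C(C)[C@@H]1C=C2[C@@H](C)CC[C@@H](CC(C(=O)OC)C(=O)CC(=O)CC(=O)CC(C)C)[C@]2(C)CC1
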